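**Retrosynthetic overview**
- Feature: azulene B is the azulene on C6 of the indenone (primed numbers). Its seven-membered ring holds the four-carbon run C4'(CH3)–C5'H–C6'H–C7'(i-Pr) next to an unsubstituted C8'–H. The run maps onto the diene of 2-isopropyl-5-methylthiophene 1,1-dioxide. C8' maps onto the exocyclic carbon of a 6-(dimethylamino)fulvene whose ring already carries C1'–CH3 and the C3'–aryl bond.
- Late disconnections: first O–Si, then the indenone five-membered ring (C3a–C3 and C1–C2) by rhodium-catalysed C–H annulation of an N-aroyl oxazolidinone with 3-(prop-1-ynyl)guaiazulene. The alkyne brings in azulene A intact, and the imide comes from the aryl bromide by carbonylation.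
- Key disconnection: C3a'–C4' and C7'–C8' by [6+4] cycloaddition with loss of SO2 and HNMe2.
- The fulvene goes back to a 1-aryl-3-methylcyclopentadiene, made by adding a monolithiated symmetric dibromide to 3-methylcyclopent-2-enone. The crowded aryl–C3' bond is therefore formed as a plain carbonyl addition.
- Ring order: benzene ring (bought), five-membered ring of azulene B (bought as the enone), seven-membered ring of azulene B (step 9), five-membered ring of the indenone (step 12). Azulene A is bought as guaiazulene.

Key step: step 9

Assumption: the target SMILES carries no stereodescriptor, so the two hindered azulenyl axes are treated as configurationally undefined and no axial control is attempted.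

"Guaiazulen-3-yl" stands for 7-isopropyl-1,4-dimethylazulen-3-yl throughout.

Step 1
Reactants: 1 methyl 3,5-dibromo-4-methylbenzoate
Product: 2 2-(3,5-dibromo-4-methylphenyl)propan-2-ol
Conditions: MeMgBr (3 equiv), THF, 0 °C to rt; aq. NH4Cl work-up
Reagents that add atoms: methylmagnesium bromide C[Mg]Br
Why: Double Grignard addition to the ester gives the tertiary carbinol, and the aryl bromides do not exchange with MeMgBr at this temperature.

Step 2
Reactants: 2 2-(3,5-dibromo-4-methylphenyl)propan-2-ol
Product: 3 triethyl{[2-(3,5-dibromo-4-methylphenyl)propan-2-yl]oxy}silane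
Conditions: TESOTf (1.3 equiv), 2,6-lutidine (2 equiv), CH2Cl2, 0 °C to rt
Reagents that add atoms: triethylsilyl triflate CC[Si](CC)(CC)OS(=O)(=O)C(F)(F)F
Why: Silyl triflate silylation with a hindered pyridine base is the standard way to cap a tertiary alcohol, and the ether removes the acidic proton before the organolithium step and later keeps this oxygen off the rhodium catalyst.

Step 3
Reactants: 3 triethyl{[2-(3,5-dibromo-4-methylphenyl)propan-2-yl]oxy}silane; 4 3-methylcyclopent-2-en-1-one
Product: 6 1-{3-bromo-2-methyl-5-[2-(triethylsilyloxy)propan-2-yl]phenyl}-3-methylcyclopent-2-en-1-ol (racemic), via aryllithium 5 (not isolated)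
Conditions: n-BuLi (1.0 equiv), THF, −78 °C; then 4 premixed with LaCl3·2LiCl (1 equiv) in THF, −78 to −20 °C; H2O quench
Reagents that add atoms: none
Why: The two bromines of 3 are equivalent, so bromine–lithium exchange with one equivalent of n-BuLi should give a single monolithio species that adds 1,2 to the enone while the lanthanum salt suppresses enolisation; the new carbinol stereocentre forms as a racemate and is erased in step 4.

Step 4
Reactants: 6 1-{3-bromo-2-methyl-5-[2-(triethylsilyloxy)propan-2-yl]phenyl}-3-methylcyclopent-2-en-1-ol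
Product: 7 3-{3-bromo-2-methyl-5-[2-(triethylsilyloxy)propan-2-yl]phenyl}-1-methylcyclopenta-1,3-diene (drawn tautomer; the 1,5-hydrogen-shift isomers interconvert)
Conditions: p-TsOH·H2O (2 mol%), CH2Cl2, 0 °C, short contact; Et3N quench; used at once
Reagents that add atoms: none
Why: In this acid-catalysed E1 dehydration the alcohol ionises to an aryl-substituted allyl cation with two tertiary termini far faster than the silyl ether on the electron-poor cumyl position is touched, and proton loss gives the cyclopentadiene.

Step 5
Reactants: 7 3-{3-bromo-2-methyl-5-[2-(triethylsilyloxy)propan-2-yl]phenyl}-1-methylcyclopenta-1,3-diene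
Product: 8 (E)-6-(dimethylamino)-2-methyl-4-{3-bromo-2-methyl-5-[2-(triethylsilyloxy)propan-2-yl]phenyl}fulvene
Conditions: Me2NCH(OMe)2 (3 equiv), toluene, 90 °C, MeOH distilled off
Reagents that add atoms: N,N-dimethylformamide dimethyl acetal COC(OC)N(C)C
Why: Aminomethylenation of a CH-acidic cyclopentadiene with an amide acetal gives the 6-aminofulvene, and condensation should take the ring position next to the small methyl group and remote from the twisted ortho-substituted aryl group, as in fulvene condensations of other 1,3-disubstituted cyclopentadienes, with NMe2 turned away from the methyl group across an easily rotating exocyclic bond.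

Step 6
Reactants: 9 2-methylthiophene
Product: 11 2-(5-methylthiophen-2-yl)propan-2-ol, via 5-methyl-2-thienyllithium 10 (not isolated)
Conditions: n-BuLi (1.05 equiv), THF, −78 to 0 °C; acetone, −78 °C to rt; H2O quench
Reagents that add atoms: acetone CC(C)=O
Why: Lithiation at the only free position next to sulfur is followed by 1,2-addition of the thienyllithium to acetone.

Step 7
Reactants: 11 2-(5-methylthiophen-2-yl)propan-2-ol
Product: 12 2-isopropyl-5-methylthiophene
Conditions: Et3SiH (1.1 equiv), CF3CO2H (3 equiv), CH2Cl2, −20 to 0 °C; aq. NaHCO3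
Reagents that add atoms: none
Why: In this ionic hydrogenation (silane/acid deoxygenation) the tertiary thienyl cation is captured by hydride, and a near-stoichiometric amount of silane at low temperature avoids reduction of the thiophene ring.

Step 8
Reactants: 12 2-isopropyl-5-methylthiophene
Product: 13 2-isopropyl-5-methylthiophene 1,1-dioxide
Conditions: mCPBA (2.5 equiv), CH2Cl2, 0 °C to rt
Reagents that add atoms: 3-chloroperoxybenzoic acid O=C(OO)c1cccc(Cl)c1
Why: Peracid oxidation at sulfur runs through the S-oxide to the 1,1-dioxide, which can be isolated because alkyl groups on both α-carbons slow its Diels–Alder self-dimerisation.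

Step 9
Reactants: 8 (E)-6-(dimethylamino)-2-methyl-4-arylfulvene (aryl as in step 5); 13 2-isopropyl-5-methylthiophene 1,1-dioxide
Product: 16 3-{3-bromo-2-methyl-5-[2-(triethylsilyloxy)propan-2-yl]phenyl}-7-isopropyl-1,4-dimethylazulene, via sulfone-bridged cycloadduct 14 (not isolated), via aminodihydroazulene 15 (not isolated)
Conditions: 13 (3 equiv, added in portions), toluene, 105 °C, slow argon sweep to carry off Me2NH and SO2, dark
Reagents that add atoms: none
Why: The amino donor polarises the fulvene so that its one unsubstituted ring carbon beside the exocyclic bond (future C3a') is the nucleophilic end of a six-electron triene ending at the exocyclic carbon (future C8'), the electron-poor sulfone diene reacts at its two α-carbons, and bond C3a'–C4' runs ahead of bond C7'–C8' in a thermally allowed, asynchronous ten-electron [6+4] cycloaddition to 14. Cheletropic loss of SO2 from the bridged sulfolene 14 gives 15, and E1cB-type loss of dimethylamine through the cyclopentadienide aromatises 15 to azulene 16. The closest known reaction type is the azulene synthesis from 6-(dialkylamino)fulvenes and thiophene 1,1-dioxides, which includes alkyl-substituted partners on both sides. The seven-membered ring is closed by an intermolecular two-bond annulation, which in the stepwise limit is a 7-exo-trig capture of the iminium carbon by the sulfonyl-stabilised allyl anion. No stereocentre survives, since all four sp3 centres of 14 are erased on aromatisation. The step needs periselectivity ([6+4] over [4+2], favoured by the amino donor that concentrates reactivity at the triene termini), site selectivity (the other flanking ring carbon carries methyl, is more hindered and has no hydrogen to lose) and orientation (the aryl-flanked nucleophilic carbon should take the methyl-bearing α-carbon, because the other orientation would force isopropyl into the peri position beside the aryl group, while the open CH(NMe2) carbon accepts the isopropyl-bearing terminus).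

Step 10
Reactants: 17 guaiazulene (7-isopropyl-1,4-dimethylazulene)
Product: 19 7-isopropyl-1,4-dimethyl-3-(prop-1-yn-1-yl)azulene, via 3-iodoguaiazulene 18 (not isolated)
Conditions: N-iodosuccinimide (1.0 equiv), THF, −40 °C, dark; then Et3N, Pd(PPh3)4 (5 mol%), CuI (10 mol%), propyne (1 M in THF, 3 equiv), −40 °C to rt
Reagents that add atoms: propyne CC#C
Why: Electrophilic iodination takes C3, the only free nucleophilic position of the five-membered ring, and immediate Sonogashira coupling in the same flask consumes the labile iodide before it can decompose.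

Step 11
Reactants: 16 3-{3-bromo-2-methyl-5-[2-(triethylsilyloxy)propan-2-yl]phenyl}-7-isopropyl-1,4-dimethylazulene
Product: 20 3-{3-(guaiazulen-3-yl)-2-methyl-5-[2-(triethylsilyloxy)propan-2-yl]benzoyl}oxazolidin-2-one
Conditions: Pd(OAc)2 (5 mol%), Xantphos (7 mol%), CO (3 bar), oxazolidin-2-one (2 equiv), Na2CO3 (2 equiv), DMAP (20 mol%), toluene, 100 °C
Reagents that add atoms: carbon monoxide [C-]#[O+]; oxazolidin-2-one O=C1NCCO1
Why: In this palladium-catalysed aminocarbonylation, oxidative addition to zerovalent palladium, CO insertion and DMAP-relayed acyl transfer to the weakly nucleophilic carbamate nitrogen give the imide without any organolithium, which would add to the azulene or deprotonate its C4' methyl group.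

Step 12
Reactants: 20 3-{3-(guaiazulen-3-yl)-2-methyl-5-[2-(triethylsilyloxy)propan-2-yl]benzoyl}oxazolidin-2-one; 19 7-isopropyl-1,4-dimethyl-3-(prop-1-yn-1-yl)azulene
Product: 21 2,6-bis(guaiazulen-3-yl)-3,7-dimethyl-4-[2-(triethylsilyloxy)propan-2-yl]-1H-inden-1-one
Conditions: [Cp*RhCl2]2 (5 mol%), AgSbF6 (20 mol%), Cu(OAc)2 (30 mol%), 19 (1.5 equiv), ClCH2CH2Cl, 110 °C, sealed tube, argon
Reagents that add atoms: none
Why: In this redox-neutral C–H annulation of an N-aroyl oxazolidinone with an internal alkyne under cationic trivalent rhodium, carbonyl-directed, acetate-assisted metalation takes the only free position ortho to the acyl group (future C3a), the alkyne inserts in the usual aryl/alkyl sense with the methyl-bearing carbon bonding to C3a and the azulenyl-bearing carbon staying on rhodium, and addition of the alkenyl–rhodium bond to the imide carbonyl with expulsion of oxazolidinone closes the five-membered ring as the 2-azulenyl-3-methylindenone; both azulenes are blocked at C1 and C3, so electrophilic metalation has no open site.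

Step 13
Reactants: 21 2,6-bis(guaiazulen-3-yl)-3,7-dimethyl-4-[2-(triethylsilyloxy)propan-2-yl]-1H-inden-1-one
Product: 22 2,6-bis(guaiazulen-3-yl)-4-(2-hydroxypropan-2-yl)-3,7-dimethyl-1H-inden-1-one (CNP0151235.0)
Conditions: TBAF (2 equiv), AcOH (2 equiv), THF, 0 °C to rt
Reagents that add atoms: none
Why: Fluoride-induced silyl ether cleavage frees the tertiary alcohol, and the acetic acid buffer keeps the medium from deprotonating the vinylogous C3 methyl group of the indenone or the azulene C4 methyl groups.

**Compound list**
1 | methyl 3,5-dibromo-4-methylbenzoate | COC(=O)c1cc(Br)c(C)c(Br)c1 | starting material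
2 | 2-(3,5-dibromo-4-methylphenyl)propan-2-ol | CC(C)(O)c1cc(Br)c(C)c(Br)c1 | intermediate
3 | triethyl{[2-(3,5-dibromo-4-methylphenyl)propan-2-yl]oxy}silane | CC[Si](CC)(CC)OC(C)(C)c1cc(Br)c(C)c(Br)c1 | intermediate
4 | 3-methylcyclopent-2-en-1-one | CC1=CC(=O)CC1 | starting material
5 | 3-bromo-2-methyl-5-[2-(triethylsilyloxy)propan-2-yl]phenyllithium (not isolated) | [Li]c1cc(C(C)(C)O[Si](CC)(CC)CC)cc(Br)c1C | intermediate
6 | 1-{3-bromo-2-methyl-5-[2-(triethylsilyloxy)propan-2-yl]phenyl}-3-methylcyclopent-2-en-1-ol (racemic) | CC1=CC(O)(c2cc(C(C)(C)O[Si](CC)(CC)CC)cc(Br)c2C)CC1 | intermediate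
7 | 3-{3-bromo-2-methyl-5-[2-(triethylsilyloxy)propan-2-yl]phenyl}-1-methylcyclopenta-1,3-diene | CC1=CC(c2cc(C(C)(C)O[Si](CC)(CC)CC)cc(Br)c2C)=CC1 | intermediate
8 | (E)-6-(dimethylamino)-2-methyl-4-{3-bromo-2-methyl-5-[2-(triethylsilyloxy)propan-2-yl]phenyl}fulvene | CN(C)/C=C1/C(C)=CC(c2cc(C(C)(C)O[Si](CC)(CC)CC)cc(Br)c2C)=C1 | intermediate
9 | 2-methylthiophene | Cc1cccs1 | starting material
10 | 5-methyl-2-thienyllithium (not isolated) | Cc1ccc([Li])s1 | intermediate
11 | 2-(5-methylthiophen-2-yl)propan-2-ol | Cc1ccc(C(C)(C)O)s1 | intermediate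
12 | 2-isopropyl-5-methylthiophene | Cc1ccc(C(C)C)s1 | intermediate
13 | 2-isopropyl-5-methylthiophene 1,1-dioxide | CC1=CC=C(C(C)C)S1(=O)=O | intermediate
14 | sulfone-bridged [6+4] cycloadduct (not isolated; racemic, relative configuration left open, all sp3 centres erased) | CN(C)C1C2=C(C)C=C(c3cc(C(C)(C)O[Si](CC)(CC)CC)cc(Br)c3C)C2C2(C)C=CC1(C(C)C)S2(=O)=O | intermediate
15 | 3-aryl-8-(dimethylamino)-7-isopropyl-1,4-dimethyl-3a,8-dihydroazulene (not isolated; configuration left open, both sp3 centres erased) | CN(C)C1C2=C(C)C=C(c3cc(C(C)(C)O[Si](CC)(CC)CC)cc(Br)c3C)C2C(C)=CC=C1C(C)C | intermediate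
16 | 3-{3-bromo-2-methyl-5-[2-(triethylsilyloxy)propan-2-yl]phenyl}-7-isopropyl-1,4-dimethylazulene | CC[Si](CC)(CC)OC(C)(C)c1cc(Br)c(C)c(-c2cc(C)c3cc(C(C)C)ccc(C)c2-3)c1 | intermediate
17 | guaiazulene | c1cc(C)c2cc(C(C)C)ccc(C)c1-2 | starting material
18 | 3-iodoguaiazulene (not isolated) | Ic1cc(C)c2cc(C(C)C)ccc(C)c1-2 | intermediate
19 | 7-isopropyl-1,4-dimethyl-3-(prop-1-yn-1-yl)azulene | CC#Cc1cc(C)c2cc(C(C)C)ccc(C)c1-2 | intermediate
20 | 3-{3-(guaiazulen-3-yl)-2-methyl-5-[2-(triethylsilyloxy)propan-2-yl]benzoyl}oxazolidin-2-one | CC[Si](CC)(CC)OC(C)(C)c1cc(C(=O)N2CCOC2=O)c(C)c(-c2cc(C)c3cc(C(C)C)ccc(C)c2-3)c1 | intermediate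
21 | 2,6-bis(guaiazulen-3-yl)-3,7-dimethyl-4-[2-(triethylsilyloxy)propan-2-yl]-1H-inden-1-one | CC1=C(c2cc(C)c3cc(C(C)C)ccc(C)c2-3)C(=O)c2c(C)c(-c3cc(C)c4cc(C(C)C)ccc(C)c3-4)cc(C(C)(C)O[Si](CC)(CC)CC)c21 | intermediate
22 | 2,6-bis(guaiazulen-3-yl)-4-(2-hydroxypropan-2-yl)-3,7-dimethyl-1H-inden-1-one | CC1=C(c2cc(C)c3cc(C(C)C)ccc(C)c2-3)C(=O)c2c(C)c(-c3cc(C)c4cc(C(C)C)ccc(C)c3-4)cc(C(C)(C)O)c21 | target

Total step count: 13.
Longest linear sequence: 9 steps (steps 1, 2, 3, 4, 5, 9, 11, 12, 13).

**Steps most likely to fail**

Step 9.
- What may go wrong: the aryl group next to the reacting fulvene carbon may slow the first bond formation. Self-dimerisation of the sulfone, its ring opening by liberated dimethylamine, [4+2] modes of the fulvene, or erosion of the orientation preference could then take over.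
- Fallback: the ring construction is given up and intact guaiazulene is arylated. Setting out from 3 (used in excess to limit double coupling) and 17, Pd(OAc)2-catalysed direct C3–H arylation (KOAc, N,N-dimethylacetamide, 130 °C) exploits the most nucleophilic free azulene position. It comes back to the route at 16 and makes no new compound.

Step 12.
- What may go wrong: cyclometalation at the C–H bond flanked by the tertiary silyloxyalkyl group may be too slow. The ortho methyl group also twists the imide out of the ring plane. Prolonged heating with a cationic metal may ionise the silyl ether.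
- Fallback: the flanking centre is flattened before the C–H step. Setting out from 20, buffered fluoride (TBAF/AcOH) gives 3-[3-(guaiazulen-3-yl)-5-(2-hydroxypropan-2-yl)-2-methylbenzoyl]oxazolidin-2-one F1. MsCl/Et3N dehydration gives 3-[3-(guaiazulen-3-yl)-2-methyl-5-(prop-1-en-2-yl)benzoyl]oxazolidin-2-one F2, whose sp2 substituent can turn its face toward the metal.
- The same rhodium annulation with 19 should then give 2,6-bis(guaiazulen-3-yl)-3,7-dimethyl-4-(prop-1-en-2-yl)-1H-inden-1-one F3. Mukaiyama hydration (Mn(dpm)3 cat., PhSiH3, O2, i-PrOH/CH2Cl2, 0 °C) is a hydrogen-atom-transfer Markovnikov hydration that should pick the 1,1-disubstituted styrene over the tetrasubstituted enone. It comes back to the route at 22.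

Step 10.
- What may go wrong: the peri-crowded, electron-rich iodide may decompose before oxidative addition, and copper may divert propyne into oxidative homocoupling.
- Fallback: the halide is avoided and the alkyne is built from a stable aldehyde. Setting out from 17, Vilsmeier–Haack formylation (POCl3, DMF, 0 °C) gives guaiazulene-3-carbaldehyde F4. The first stage of the Corey–Fuchs sequence (CBr4, PPh3, CH2Cl2, 0 °C) gives 3-(2,2-dibromovinyl)guaiazulene F5.
- n-BuLi (2 equiv, THF, −78 °C, where exchange and rearrangement outrun addition to the seven-membered ring) gives lithium (guaiazulen-3-yl)acetylide F6. Trapping F6 with MeI comes back to the route at 19.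

**Further compounds**
F0 | step 9 | none | none
F1 | step 12 | 3-[3-(guaiazulen-3-yl)-5-(2-hydroxypropan-2-yl)-2-methylbenzoyl]oxazolidin-2-one | CC(C)(O)c1cc(C(=O)N2CCOC2=O)c(C)c(-c2cc(C)c3cc(C(C)C)ccc(C)c2-3)c1
F2 | step 12 | 3-[3-(guaiazulen-3-yl)-2-methyl-5-(prop-1-en-2-yl)benzoyl]oxazolidin-2-one | C=C(C)c1cc(C(=O)N2CCOC2=O)c(C)c(-c2cc(C)c3cc(C(C)C)ccc(C)c2-3)c1
F3 | step 12 | 2,6-bis(guaiazulen-3-yl)-3,7-dimethyl-4-(prop-1-en-2-yl)-1H-inden-1-one | CC1=C(c2cc(C)c3cc(C(C)C)ccc(C)c2-3)C(=O)c2c(C)c(-c3cc(C)c4cc(C(C)C)ccc(C)c3-4)cc(C(C)=C)c21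
F4 | step 10 | guaiazulene-3-carbaldehyde | O=Cc1cc(C)c2cc(C(C)C)ccc(C)c1-2
F5 | step 10 | 3-(2,2-dibromovinyl)guaiazulene | BrC(Br)=Cc1cc(C)c2cc(C(C)C)ccc(C)c1-2
F6 | step 10 | lithium (guaiazulen-3-yl)acetylide | [Li]C#Cc1cc(C)c2cc(C(C)C)ccc(C)c1-2
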